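**Retrosynthetic overview**

- The target is reached by global deprotection of its 4-O-Boc penta-O-TBS derivative. The four benzene rings are bought, and the dihydrofuran ring (O1, C2, C3, C3a, C7a) is the only ring of the skeleton that is made, and it is made last.
- That ring is closed in a one-pot three-component cascade: aryl Grignard + 2,6-bis(Boc-oxy)benzaldehyde gives the C3–aryl bond and releases an o-quinone methide; a chiral sulfonium benzylide then forms C2–C3; the phenoxide closes O1–C2 (formal [4+1]).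
- Enabling feature: C3a lies between two oxygen-bearing ring carbons (C7a–O1 and C4–OH), so the benzo ring is a 2-substituted resorcinol. A 2,6-bis(Boc-oxy)benzaldehyde therefore has two equivalent carbonates: one is the trigger and leaving group whose phenol oxygen becomes O1, the other ends as the protected C4–OH. C2 is a para-oxygenated benzylic carbon and so can be delivered as an ylide carbon.
- Components: the stilbene aldehyde (from 4-bromo-2,6-dimethoxybenzaldehyde by demethylation, Boc protection and Heck reaction), the aryl bromide from 5-bromoresorcinol, and the sulfonium salt from 3,4-dihydroxybenzaldehyde.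
- Absolute configuration comes from a C2-symmetric (2S,5S)-2,5-dimethylthiolane; its ring is a temporary one, made in step 10 and released in step 12.

Key step: step 12

Assumption: the SMILES encodes (2S,3S), which is the 2,3-trans-dihydrobenzofuran; benzofuran numbering (O1, C2, C3, C3a, C4–C7, C7a) is used throughout.

**Route**

Step 1
Reactants: 1 4-bromo-2,6-dimethoxybenzaldehyde
Product: 2 4-bromo-2,6-dihydroxybenzaldehyde
Conditions: BBr3 (3 equiv), CH2Cl2, −78 °C → rt; then H2O
Reagents that add atoms: none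
Why: BBr3 cleavage of aryl methyl ethers is fast ortho to the chelating formyl group and is placed here because the methyl ether that the target keeps enters only in step 4.

Step 2
Reactants: 2 4-bromo-2,6-dihydroxybenzaldehyde
Product: 3 4-bromo-2,6-bis[(tert-butoxycarbonyl)oxy]benzaldehyde
Conditions: Boc2O (2.4 equiv), DMAP (5 mol%), i-Pr2NEt, THF, 0 °C → rt
Reagents that add atoms: di-tert-butyl dicarbonate CC(C)(C)OC(=O)OC(=O)OC(C)(C)C
Why: DMAP-catalysed O-acylation of both phenols (carbonate formation) should give the ortho-Boc-oxy aldehyde that the anionic o-quinone methide cascade requires.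

Step 3
Reactants: 4 2-methoxy-4-vinylphenol
Product: 5 tert-butyl(2-methoxy-4-vinylphenoxy)dimethylsilane
Conditions: TBSCl, imidazole, DMF, 0 °C → rt (BHT trace)
Reagents that add atoms: tert-butyldimethylsilyl chloride CC(C)(C)[Si](C)(C)Cl
Why: Silylation of the phenol (silyl ether formation) masks the only acidic proton of the styrene before the organometallic steps.

Step 4
Reactants: 3 4-bromo-2,6-bis[(tert-butoxycarbonyl)oxy]benzaldehyde; 5 tert-butyl(2-methoxy-4-vinylphenoxy)dimethylsilane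
Product: 6 (E)-2,6-bis[(tert-butoxycarbonyl)oxy]-4-[4-(tert-butyldimethylsilyloxy)-3-methoxystyryl]benzaldehyde
Conditions: Pd2(dba)3 (1.5 mol%), [HP(t-Bu)3]BF4 (6 mol%), Cy2NMe (1.2 equiv), dioxane, rt
Reagents that add atoms: none
Why: A Mizoroki–Heck reaction with the Pd/P(t-Bu)3/Cy2NMe system should couple the activated aryl bromide at room temperature, so that the base-labile aryl carbonates and the silyl ether survive, and syn-insertion followed by syn-β-hydride elimination sets the E alkene.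

Step 5
Reactants: 7 5-bromobenzene-1,3-diol
Product: 8 1-bromo-3,5-bis(tert-butyldimethylsilyloxy)benzene
Conditions: TBSCl (2.3 equiv), imidazole, DMF, rt
Reagents that add atoms: tert-butyldimethylsilyl chloride CC(C)(C)[Si](C)(C)Cl
Why: Standard bis-silylation of a resorcinol (silyl ether formation) gives an aryl bromide that tolerates magnesium insertion.

Step 6
Reactants: 9 3,4-dihydroxybenzaldehyde
Product: 10 3,4-bis(tert-butyldimethylsilyloxy)benzaldehyde
Conditions: TBSCl (2.3 equiv), imidazole, DMF, rt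
Reagents that add atoms: tert-butyldimethylsilyl chloride CC(C)(C)[Si](C)(C)Cl
Why: Bis-silylation of the catechol (silyl ether formation) gives a protecting pattern that survives hydride, ylide and Grignard chemistry and is removed at the end without touching a methyl ether.

Step 7
Reactants: 10 3,4-bis(tert-butyldimethylsilyloxy)benzaldehyde
Product: 11 [3,4-bis(tert-butyldimethylsilyloxy)phenyl]methanol
Conditions: NaBH4, THF/MeOH, 0 °C
Reagents that add atoms: none
Why: Borohydride reduction of the aldehyde to the benzylic alcohol leaves aryl silyl ethers untouched.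

Step 8
Reactants: 11 [3,4-bis(tert-butyldimethylsilyloxy)phenyl]methanol
Product: 12 4-(bromomethyl)-1,2-bis(tert-butyldimethylsilyloxy)benzene
Conditions: CBr4, PPh3, CH2Cl2, 0 °C; used at once
Reagents that add atoms: carbon tetrabromide BrC(Br)(Br)Br
Why: The Appel reaction converts the benzylic alcohol into the bromide under neutral conditions that the silyl ethers tolerate.

Step 9
Reactants: 13 (2R,5R)-hexane-2,5-diol
Product: 14 (2R,5R)-hexane-2,5-diyl dimethanesulfonate
Conditions: MsCl (2.4 equiv), Et3N, CH2Cl2, −20 → 0 °C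
Reagents that add atoms: methanesulfonyl chloride CS(=O)(=O)Cl
Why: O-Sulfonylation (mesylation) activates both secondary alcohols with retention, since no bond to a stereocentre is broken.

Step 10
Reactants: 14 (2R,5R)-hexane-2,5-diyl dimethanesulfonate
Product: 15 (2S,5S)-2,5-dimethylthiolane
Conditions: Na2S·9H2O, EtOH, rt; distillation
Reagents that add atoms: sodium sulfide [Na+].[Na+].[S-2]
Why: Double SN2 displacement by sulfide (thioether formation, the second one a 5-exo-tet closure) inverts both centres, so the (2R,5R) diol gives the (2S,5S) sulfide.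

Step 11
Reactants: 12 4-(bromomethyl)-1,2-bis(tert-butyldimethylsilyloxy)benzene; 15 (2S,5S)-2,5-dimethylthiolane
Product: 16 (2S,5S)-1-[3,4-bis(tert-butyldimethylsilyloxy)benzyl]-2,5-dimethylthiolan-1-ium trifluoromethanesulfonate
Conditions: AgOTf (1.0 equiv), 15 (1.5 equiv), CH2Cl2, 0 °C → rt, dark; filtration, precipitation from Et2O
Reagents that add atoms: silver trifluoromethanesulfonate [Ag+].[O-]S(=O)(=O)C(F)(F)F
Why: Silver-assisted S-alkylation of the sulfide (sulfonium salt formation) should be clean, and because the sulfide is C2-symmetric both lone pairs give the same single salt with a non-nucleophilic counter-ion.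

Step 12
Reactants: 6 (E)-2,6-bis[(tert-butoxycarbonyl)oxy]-4-[4-(tert-butyldimethylsilyloxy)-3-methoxystyryl]benzaldehyde; 8 1-bromo-3,5-bis(tert-butyldimethylsilyloxy)benzene; 16 (2S,5S)-1-[3,4-bis(tert-butyldimethylsilyloxy)benzyl]-2,5-dimethylthiolan-1-ium trifluoromethanesulfonate
Product: 23 (2S,3S)-4-O-Boc-penta-O-TBS-protected target, via aryl Grignard reagent 17 (not isolated), via thiolanium benzylide 18 (not isolated), via magnesium alkoxide 19 (not isolated), via carbonate-shifted phenoxide 20 (not isolated), via o-quinone methide 21 (not isolated), via sulfonium phenoxide betaine 22 (not isolated)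
Conditions: (a) 8, Mg, THF, 45 °C; (b) 16 (1.3 equiv), LiHMDS (1.25 equiv), THF, −78 °C; (c) 6 + Grignard solution (1.05 equiv), THF, −78 °C, 30 min; then ylide solution by cannula, −78 → −20 °C; aq. NH4Cl
Reagents that add atoms: none
Why: Proposed new method: Grignard reagent 17 adds to the formyl group of 6, alkoxide 19 takes over one of the two equivalent Boc groups (O→O shift, 20) and the phenoxide then expels tert-butyl carbonate to release o-quinone methide 21 at low temperature; ylide 18 adds to its exocyclic carbon with rearomatisation (C2–C3 bond, betaine 22) and the phenoxide displaces the thiolane from the benzylic carbon (O1–C2 bond). The closest known reactions are the anionic three-component cascade of o-(Boc-oxy)benzaldehydes with two organometallic reagents through such o-quinone methides, and the [4+1] annulation of o-quinone methides with sulfonium and chiral ammonium ylides to trans-2,3-dihydrobenzofurans; new is a semistabilised chiral thiolanium benzylide as the second nucleophile of the one-pot cascade. The dihydrofuran ring closes in a 5-exo-tet SN2 displacement with inversion at C2. C2 is set by the reagent: as in aldehyde epoxidation with C2-symmetric 2,5-dimethylthiolanium benzylides, the ylide should react in the conformer with its aryl group on the lone-pair side and on the face away from the ring methyl group that is cis to the ylide carbon, which for the (2S,5S) sulfide leads after inversion to 2S, while C3 is set relative to C2 by the anti arrangement of the two aryl groups in the addition, giving the trans (2S,3S) isomer. The step needs chemoselectivity (1,2-addition of 17 before attack on a carbonate; addition of 18 to 21 faster than ylide rearrangement or acyl transfer), which the order of addition at −78 °C and the high electrophilicity of 21 should secure, and it needs no regiocontrol because the two carbonates of 6 are equivalent.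

Step 13
Reactants: 23 (2S,3S)-4-O-Boc-penta-O-TBS-protected target
Product: 25 the target (2S,3S)-hexaphenol, via penta-O-TBS 4-phenol 24 (not isolated)
Conditions: (i) piperidine (5 equiv), THF, rt, Ar; (ii) KHF2 (10 equiv), MeOH, rt, Ar; one pot
Reagents that add atoms: none
Why: Aminolysis of the base-labile aryl tert-butyl carbonate followed by bifluoride cleavage of the five aryl silyl ethers (desilylation) runs near neutrality, so the methyl ether, the stilbene and both stereocentres should remain untouched.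

**Compound list**

1 | 4-bromo-2,6-dimethoxybenzaldehyde | COc1cc(Br)cc(OC)c1C=O | starting material
2 | 4-bromo-2,6-dihydroxybenzaldehyde | O=Cc1c(O)cc(Br)cc1O | intermediate
3 | 4-bromo-2,6-bis[(tert-butoxycarbonyl)oxy]benzaldehyde | CC(C)(C)OC(=O)Oc1cc(Br)cc(OC(=O)OC(C)(C)C)c1C=O | intermediate
4 | 2-methoxy-4-vinylphenol | COc1cc(C=C)ccc1O | starting material
5 | tert-butyl(2-methoxy-4-vinylphenoxy)dimethylsilane | COc1cc(C=C)ccc1O[Si](C)(C)C(C)(C)C | intermediate
6 | (E)-2,6-bis[(tert-butoxycarbonyl)oxy]-4-[4-(tert-butyldimethylsilyloxy)-3-methoxystyryl]benzaldehyde | COc1cc(/C=C/c2cc(OC(=O)OC(C)(C)C)c(C=O)c(OC(=O)OC(C)(C)C)c2)ccc1O[Si](C)(C)C(C)(C)C | intermediate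
7 | 5-bromobenzene-1,3-diol | Oc1cc(O)cc(Br)c1 | starting material
8 | 1-bromo-3,5-bis(tert-butyldimethylsilyloxy)benzene | CC(C)(C)[Si](C)(C)Oc1cc(Br)cc(O[Si](C)(C)C(C)(C)C)c1 | intermediate
9 | 3,4-dihydroxybenzaldehyde | O=Cc1ccc(O)c(O)c1 | starting material
10 | 3,4-bis(tert-butyldimethylsilyloxy)benzaldehyde | O=Cc1ccc(O[Si](C)(C)C(C)(C)C)c(O[Si](C)(C)C(C)(C)C)c1 | intermediate
11 | [3,4-bis(tert-butyldimethylsilyloxy)phenyl]methanol | OCc1ccc(O[Si](C)(C)C(C)(C)C)c(O[Si](C)(C)C(C)(C)C)c1 | intermediate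
12 | 4-(bromomethyl)-1,2-bis(tert-butyldimethylsilyloxy)benzene | BrCc1ccc(O[Si](C)(C)C(C)(C)C)c(O[Si](C)(C)C(C)(C)C)c1 | intermediate
13 | (2R,5R)-hexane-2,5-diol | C[C@@H](O)CC[C@@H](C)O | starting material
14 | (2R,5R)-hexane-2,5-diyl dimethanesulfonate | C[C@@H](OS(C)(=O)=O)CC[C@@H](C)OS(C)(=O)=O | intermediate
15 | (2S,5S)-2,5-dimethylthiolane | C[C@H]1CC[C@H](C)S1 | intermediate
16 | (2S,5S)-1-[3,4-bis(tert-butyldimethylsilyloxy)benzyl]-2,5-dimethylthiolan-1-ium trifluoromethanesulfonate | C[C@H]1CC[C@H](C)[S+]1Cc1ccc(O[Si](C)(C)C(C)(C)C)c(O[Si](C)(C)C(C)(C)C)c1.[O-]S(=O)(=O)C(F)(F)F | intermediate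
17 | [3,5-bis(tert-butyldimethylsilyloxy)phenyl]magnesium bromide | CC(C)(C)[Si](C)(C)Oc1cc([Mg]Br)cc(O[Si](C)(C)C(C)(C)C)c1 | intermediate
18 | (2S,5S)-2,5-dimethylthiolanium [3,4-bis(tert-butyldimethylsilyloxy)phenyl]methylide | C[C@H]1CC[C@H](C)[S+]1[CH-]c1ccc(O[Si](C)(C)C(C)(C)C)c(O[Si](C)(C)C(C)(C)C)c1 | intermediate
19 | bromomagnesium alkoxide of {2,6-bis(Boc-oxy)-4-[(E)-4-(TBS-oxy)-3-methoxystyryl]phenyl}[3,5-bis(TBS-oxy)phenyl]methanol (racemic at the carbinol carbon) | COc1cc(/C=C/c2cc(OC(=O)OC(C)(C)C)c(C(O[Mg]Br)c3cc(O[Si](C)(C)C(C)(C)C)cc(O[Si](C)(C)C(C)(C)C)c3)c(OC(=O)OC(C)(C)C)c2)ccc1O[Si](C)(C)C(C)(C)C | intermediate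
20 | bromomagnesium 3-(Boc-oxy)-2-{(Boc-oxy)[3,5-bis(TBS-oxy)phenyl]methyl}-5-[(E)-4-(TBS-oxy)-3-methoxystyryl]phenoxide | COc1cc(/C=C/c2cc(O[Mg]Br)c(C(OC(=O)OC(C)(C)C)c3cc(O[Si](C)(C)C(C)(C)C)cc(O[Si](C)(C)C(C)(C)C)c3)c(OC(=O)OC(C)(C)C)c2)ccc1O[Si](C)(C)C(C)(C)C | intermediate
21 | 6-{[3,5-bis(TBS-oxy)phenyl]methylidene}-5-(Boc-oxy)-3-[(E)-4-(TBS-oxy)-3-methoxystyryl]cyclohexa-2,4-dien-1-one (o-quinone methide) | COc1cc(/C=C/C2=CC(=O)C(=Cc3cc(O[Si](C)(C)C(C)(C)C)cc(O[Si](C)(C)C(C)(C)C)c3)C(OC(=O)OC(C)(C)C)=C2)ccc1O[Si](C)(C)C(C)(C)C | intermediate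
22 | betaine: 3-(Boc-oxy)-5-styryl-phenoxide carrying at its 2-position the (S)-configured diarylmethine carbon (future C3) bonded to the (R)-configured carbon (future C2) that bears the 3,4-bis(TBS-oxy)phenyl group and the (2S,5S)-2,5-dimethylthiolanium group | [O-]c1cc(/C=C/c2ccc(O[Si](C)(C)C(C)(C)C)c(OC)c2)cc(OC(=O)OC(C)(C)C)c1[C@H](c1cc(O[Si](C)(C)C(C)(C)C)cc(O[Si](C)(C)C(C)(C)C)c1)[C@H](c1ccc(O[Si](C)(C)C(C)(C)C)c(O[Si](C)(C)C(C)(C)C)c1)[S+]1[C@@H](C)CC[C@@H]1C | intermediate
23 | tert-butyl (2S,3S)-2-[3,4-bis(TBS-oxy)phenyl]-3-[3,5-bis(TBS-oxy)phenyl]-6-[(E)-4-(TBS-oxy)-3-methoxystyryl]-2,3-dihydro-1-benzofuran-4-yl carbonate | COc1cc(/C=C/c2cc(OC(=O)OC(C)(C)C)c3c(c2)O[C@H](c2ccc(O[Si](C)(C)C(C)(C)C)c(O[Si](C)(C)C(C)(C)C)c2)[C@H]3c2cc(O[Si](C)(C)C(C)(C)C)cc(O[Si](C)(C)C(C)(C)C)c2)ccc1O[Si](C)(C)C(C)(C)C | intermediate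
24 | (2S,3S)-2-[3,4-bis(TBS-oxy)phenyl]-3-[3,5-bis(TBS-oxy)phenyl]-6-[(E)-4-(TBS-oxy)-3-methoxystyryl]-2,3-dihydro-1-benzofuran-4-ol | COc1cc(/C=C/c2cc(O)c3c(c2)O[C@H](c2ccc(O[Si](C)(C)C(C)(C)C)c(O[Si](C)(C)C(C)(C)C)c2)[C@H]3c2cc(O[Si](C)(C)C(C)(C)C)cc(O[Si](C)(C)C(C)(C)C)c2)ccc1O[Si](C)(C)C(C)(C)C | intermediate
25 | (2S,3S)-2-(3,4-dihydroxyphenyl)-3-(3,5-dihydroxyphenyl)-6-[(E)-4-hydroxy-3-methoxystyryl]-2,3-dihydro-1-benzofuran-4-ol | COc1cc(/C=C/c2cc(O)c3c(c2)O[C@H](c2ccc(O)c(O)c2)[C@H]3c2cc(O)cc(O)c2)ccc1O | target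

**Summary**

Total step count: 13. Longest linear sequence: 6 steps (steps 6, 7, 8, 11, 12, 13).

Steps most likely to fail:

1. Step 12 (proposed new method). The ylide may rearrange or be acylated by a carbonate before the o-quinone methide is released, the o-quinone methide may oligomerise, and facial selectivity at C2 or C3 may be poor. The fallback uses known chemistry and closes the same ring through the C2–C3 bond by an enantioselective rhodium donor/donor-carbene C–H insertion; it sets out from 2 and comes back at 25. Mono-O-alkylation of 2 with bromide 12 (K2CO3, acetone, rt; the remaining chelated hydroxyl reacts far more slowly) should give 4-bromo-2-{[3,4-bis(TBS-oxy)phenyl]methoxy}-6-hydroxybenzaldehyde F1. Silylation (TBSCl, imidazole) gives its 6-O-TBS ether F2, and Heck coupling with 5 under the conditions of step 4 gives the stilbene aldehyde F3. Addition of Grignard reagent 17 at −78 °C with a cold acetic acid quench, to suppress O→O silyl shift, should give the diaryl carbinol F4. Dess–Martin oxidation gives the diaryl ketone F5, and condensation with hydrazine hydrate (AcOH, EtOH, 70 °C) gives the hydrazone F6. Oxidation with MnO2 gives the diaryldiazomethane F7, which is not isolated; a chiral dirhodium catalyst of the Rh2(PTAD)4 type, in the antipode that leads to 3S, should convert it by insertion into the benzylic ether C–H bond into the cis-(2R,3S)-dihydrobenzofuran F8. Brief treatment with catalytic trifluoroacetic acid (CH2Cl2, 0 °C) should epimerise C2 alone, through reversible ionisation of the para-oxygenated benzylic C–O bond, to the trans-(2S,3S) hexakis-TBS ether F9. KHF2 in MeOH, as in stage (ii) of step 13, then gives 25.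

2. Step 13. The electron-rich hexaphenol may degrade by oxidation during deprotection and isolation, aminolysis of the hindered carbonate may stay incomplete, and the carbonate may migrate among liberated phenoxides. The fallback sets out from 23 and comes back at 25. TBAF·3H2O (THF, 0 °C, Ar) should remove the five silyl groups and hydrolyse the carbonate; the crude phenolate is acetylated in the same flask (Ac2O, pyridine, DMAP) to the air-stable, chromatographable hexaacetate F10. Catalytic K2CO3 in degassed MeOH at 0 °C (transesterification), followed by neutralisation with acidic resin, should then give 25.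

3. Step 11. The electron-rich benzylic bromide may ionise and self-alkylate before S-alkylation, alkylation of the hindered sulfide may be slow, and the salt may revert by dealkylation during isolation. The fallback sets out from alcohol 11 and sulfide 15 and comes back at 16. The alcohol is activated with Tf2O and 2,6-lutidine in CH2Cl2 at −78 °C in the presence of 15, so that the benzylic triflate is captured as it forms and the sulfonium triflate 16 results without a benzylic halide or a silver salt. This fallback makes no compound outside the list (F0).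

**Further compounds**

F1 | step 12 | 4-bromo-2-{[3,4-bis(tert-butyldimethylsilyloxy)phenyl]methoxy}-6-hydroxybenzaldehyde | O=Cc1c(O)cc(Br)cc1OCc1ccc(O[Si](C)(C)C(C)(C)C)c(O[Si](C)(C)C(C)(C)C)c1
F2 | step 12 | 4-bromo-2-{[3,4-bis(tert-butyldimethylsilyloxy)phenyl]methoxy}-6-(tert-butyldimethylsilyloxy)benzaldehyde | O=Cc1c(O[Si](C)(C)C(C)(C)C)cc(Br)cc1OCc1ccc(O[Si](C)(C)C(C)(C)C)c(O[Si](C)(C)C(C)(C)C)c1
F3 | step 12 | (E)-2-{[3,4-bis(TBS-oxy)phenyl]methoxy}-6-(TBS-oxy)-4-[4-(TBS-oxy)-3-methoxystyryl]benzaldehyde | COc1cc(/C=C/c2cc(O[Si](C)(C)C(C)(C)C)c(C=O)c(OCc3ccc(O[Si](C)(C)C(C)(C)C)c(O[Si](C)(C)C(C)(C)C)c3)c2)ccc1O[Si](C)(C)C(C)(C)C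
F4 | step 12 | [3,5-bis(TBS-oxy)phenyl]{2-{[3,4-bis(TBS-oxy)phenyl]methoxy}-6-(TBS-oxy)-4-[(E)-4-(TBS-oxy)-3-methoxystyryl]phenyl}methanol (racemic) | COc1cc(/C=C/c2cc(O[Si](C)(C)C(C)(C)C)c(C(O)c3cc(O[Si](C)(C)C(C)(C)C)cc(O[Si](C)(C)C(C)(C)C)c3)c(OCc3ccc(O[Si](C)(C)C(C)(C)C)c(O[Si](C)(C)C(C)(C)C)c3)c2)ccc1O[Si](C)(C)C(C)(C)C
F5 | step 12 | [3,5-bis(TBS-oxy)phenyl]{2-{[3,4-bis(TBS-oxy)phenyl]methoxy}-6-(TBS-oxy)-4-[(E)-4-(TBS-oxy)-3-methoxystyryl]phenyl}methanone | COc1cc(/C=C/c2cc(O[Si](C)(C)C(C)(C)C)c(C(=O)c3cc(O[Si](C)(C)C(C)(C)C)cc(O[Si](C)(C)C(C)(C)C)c3)c(OCc3ccc(O[Si](C)(C)C(C)(C)C)c(O[Si](C)(C)C(C)(C)C)c3)c2)ccc1O[Si](C)(C)C(C)(C)C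
F6 | step 12 | hydrazone of ketone F5 | COc1cc(/C=C/c2cc(O[Si](C)(C)C(C)(C)C)c(C(=NN)c3cc(O[Si](C)(C)C(C)(C)C)cc(O[Si](C)(C)C(C)(C)C)c3)c(OCc3ccc(O[Si](C)(C)C(C)(C)C)c(O[Si](C)(C)C(C)(C)C)c3)c2)ccc1O[Si](C)(C)C(C)(C)C
F7 | step 12 | diaryldiazomethane from hydrazone F6 | COc1cc(/C=C/c2cc(O[Si](C)(C)C(C)(C)C)c(C(=[N+]=[N-])c3cc(O[Si](C)(C)C(C)(C)C)cc(O[Si](C)(C)C(C)(C)C)c3)c(OCc3ccc(O[Si](C)(C)C(C)(C)C)c(O[Si](C)(C)C(C)(C)C)c3)c2)ccc1O[Si](C)(C)C(C)(C)C
F8 | step 12 | cis-(2R,3S)-2-[3,4-bis(TBS-oxy)phenyl]-3-[3,5-bis(TBS-oxy)phenyl]-4-(TBS-oxy)-6-[(E)-4-(TBS-oxy)-3-methoxystyryl]-2,3-dihydro-1-benzofuran | COc1cc(/C=C/c2cc(O[Si](C)(C)C(C)(C)C)c3c(c2)O[C@@H](c2ccc(O[Si](C)(C)C(C)(C)C)c(O[Si](C)(C)C(C)(C)C)c2)[C@H]3c2cc(O[Si](C)(C)C(C)(C)C)cc(O[Si](C)(C)C(C)(C)C)c2)ccc1O[Si](C)(C)C(C)(C)C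
F9 | step 12 | trans-(2S,3S)-2-[3,4-bis(TBS-oxy)phenyl]-3-[3,5-bis(TBS-oxy)phenyl]-4-(TBS-oxy)-6-[(E)-4-(TBS-oxy)-3-methoxystyryl]-2,3-dihydro-1-benzofuran | COc1cc(/C=C/c2cc(O[Si](C)(C)C(C)(C)C)c3c(c2)O[C@H](c2ccc(O[Si](C)(C)C(C)(C)C)c(O[Si](C)(C)C(C)(C)C)c2)[C@H]3c2cc(O[Si](C)(C)C(C)(C)C)cc(O[Si](C)(C)C(C)(C)C)c2)ccc1O[Si](C)(C)C(C)(C)C
F10 | step 13 | hexaacetate of the target, (2S,3S) | COc1cc(/C=C/c2cc(OC(C)=O)c3c(c2)O[C@H](c2ccc(OC(C)=O)c(OC(C)=O)c2)[C@H]3c2cc(OC(C)=O)cc(OC(C)=O)c2)ccc1OC(C)=O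
F0 | step 11 | none | none
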